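**Plan**

- Numbering used: THF ring O1, C2 (aryl), C3 (bears C9H2OH), C4 (bears benzylic C7'H2), C5H2; side chain C7'' (carbinol) and C8'' (aryloxy carbon).
- Retrosynthetic cuts, in order: C9 CH2OH back to CO2H; the C7'–H bond and all benzyl-type protecting groups back to one hydrogenolysis of a γ-aryl lactone C9(=O)–O–C7' (a temporary ring); C2–C3 and C5–C4 together, giving an aryl carbonyl ylide (C2–O1–C5) and the C3=C4 bond of an (S)-5-aryl-2(5H)-furanone; the butenolide to an aryl aldehyde plus methyl propiolate; C7''–C8'' by a glycolate aldol.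
- Enabling feature: in the THF ring O1 lies between aryl-bearing C2 and unsubstituted C5 (a carbonyl ylide), while C3 and C4 carry cis carbons (C9, which can be a carbonyl, and benzylic C7') that can be tied into a lactone ring. That ring activates and locks the C3=C4 alkene, and its C7' stereocentre steers the facial selectivity before being erased.
- Forward order: side chain by aldol, 1,3-dioxane protection, formylation, butenolide ring, THF ring fused to the lactone (key step), lactone opened with loss of all benzyl-type groups, acid reduced.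
- Stereochemistry: 7''R,8''R from the (S)-4-benzyloxazolidinone (Evans syn aldol); butenolide C5 from Zn–ProPhenol alkynylation; THF C3/C4 from addition anti to that centre (cis by the ring); C2 from exo approach of the ylide.

Key step: step 9

Remark: compounds 1, 2, 4, 9 and 13 are taken as purchasable; the ProPhenol enantiomer is specified by the aldehyde face it serves (Si), since that is what fixes the (R)-carbinol.
Abbreviations in names: BnV = 4-(benzyloxy)-3-methoxyphenyl; Q = 4-{[(2S,4R,5R)-4-BnV-2-phenyl-1,3-dioxan-5-yl]oxy}-3-methoxyphenyl.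

**Route**

Step 1
Reactants: 1 4-bromo-2-methoxyphenol; 2 (S)-4-benzyl-3-(chloroacetyl)oxazolidin-2-one
Product: 3 (S)-4-benzyl-3-[(4-bromo-2-methoxyphenoxy)acetyl]oxazolidin-2-one
Conditions: K2CO3, NaI (cat.), acetone, rt to 40 °C
Reagents that add atoms: none
Why: Williamson O-alkylation of the phenoxide at the activated α-halo imide should be faster than any attack on the imide carbonyls.

Step 2
Reactants: 3 (S)-4-benzyl-3-[(4-bromo-2-methoxyphenoxy)acetyl]oxazolidin-2-one; 4 4-(benzyloxy)-3-methoxybenzaldehyde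
Product: 5 (S)-4-benzyl-3-[(2S,3R)-3-BnV-2-(4-bromo-2-methoxyphenoxy)-3-hydroxypropanoyl]oxazolidin-2-one
Conditions: Bu2BOTf, iPr2NEt, CH2Cl2, −78 to 0 °C; then 4, −78 to 0 °C; pH 7 buffer, H2O2, MeOH
Reagents that add atoms: none
Why: Evans syn glycolate aldol: the Z-boron enolate reacts through a Zimmerman–Traxler chair on the face opposite the 4-benzyl group, which should set both side-chain centres in the threo (7''R,8''R) sense.

Step 3
Reactants: 5 aldol adduct
Product: 6 (1R,2R)-1-BnV-2-(4-bromo-2-methoxyphenoxy)propane-1,3-diol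
Conditions: LiBH4, MeOH (1 equiv), THF, 0 °C
Reagents that add atoms: none
Why: reductive removal of the Evans auxiliary at the exocyclic imide carbonyl; aryl bromide, ethers and both stereocentres should be untouched.

Step 4
Reactants: 6 diol
Product: 7 (2S,4R,5R)-4-BnV-5-(4-bromo-2-methoxyphenoxy)-2-phenyl-1,3-dioxane
Conditions: PhCH(OMe)2, PPTS (cat.), benzene, 60 °C
Reagents that add atoms: benzaldehyde dimethyl acetal COC(OC)c1ccccc1
Why: transacetalisation to the six-membered benzylidene acetal under thermodynamic control, which should place the phenyl group equatorial (2S, cis to the 4-aryl group); PPTS is mild enough not to ionise the benzylic C–O bond.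

Step 5
Reactants: 7 aryl bromide
Product: 8 4-{[(2S,4R,5R)-4-BnV-2-phenyl-1,3-dioxan-5-yl]oxy}-3-methoxybenzaldehyde (Q-CHO)
Conditions: n-BuLi, THF, −78 °C; DMF, −78 to 0 °C; H2O
Reagents that add atoms: N,N-dimethylformamide CN(C)C=O
Why: bromine–lithium exchange at −78 °C is faster than any deprotonation, and the aryllithium is formylated by DMF (Bouveault-type formylation).

Step 6
Reactants: 8 Q-CHO; 9 methyl propiolate
Product: 10 methyl (R)-4-hydroxy-4-Q-but-2-ynoate
Conditions: Me2Zn, ProPhenol ligand (20 mol %, Si-face-selective enantiomer), Ph3PO (40 mol %), toluene, 4 °C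
Reagents that add atoms: none
Why: Zn–ProPhenol catalysed asymmetric alkynylation of an aryl aldehyde; the dinuclear zinc catalyst should deliver the alkynyl group to the Si face (catalyst control, the existing centres being remote) to set the (R)-carbinol.

Step 7
Reactants: 10 propargylic alcohol
Product: 12 (S)-5-Q-furan-2(5H)-one, via Z-hydroxy enoate 11 (not isolated)
Conditions: H2 (1 atm), Lindlar catalyst, quinoline, EtOAc, rt; then PPTS (cat.), CH2Cl2, rt
Reagents that add atoms: none
Why: Lindlar cis-semihydrogenation gives the Z-enoate whose γ-hydroxyl lactonises onto the cis ester; the carbinol centre is not touched (its descriptor changes to S only through CIP priorities).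

Step 8
Reactants: 4 4-(benzyloxy)-3-methoxybenzaldehyde; 13 (trimethylsilyl)methanol
Product: 14 4-(benzyloxy)-3-methoxybenzaldehyde bis[(trimethylsilyl)methyl] acetal
Conditions: 13 (2.5 equiv in all), TsOH (cat.), benzene, reflux, Dean–Stark
Reagents that add atoms: (trimethylsilyl)methanol, second equivalent C[Si](C)(C)CO
Why: acid-catalysed acetalisation of the aldehyde with two molecules of the alcohol (hemiacetal, oxocarbenium ion, acetal), driven to completion by azeotropic removal of the one molecule of water that is formed.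

Step 9
Reactants: 14 bis(silylmethyl) acetal; 12 (S)-5-Q-furan-2(5H)-one
Product: 17 (3S,3aR,6S,6aS)-6-BnV-3-Q-tetrahydro-1H,3H-furo[3,4-c]furan-1-one, via α-chlorobenzyl silylmethyl ether 15 (not isolated), via carbonyl ylide 16 (not isolated)
Conditions: 14 (3 equiv), AcCl, CH2Cl2, 0 °C to rt, evaporate; then 12 (1 equiv), CsF (2.5 equiv, in portions), MeCN, 0 °C to rt
Reagents that add atoms: none
Why: Acetyl chloride turns acetal 14 into α-chloro ether 15, whose fluoride-triggered 1,3-elimination (ionisation to the aryl oxocarbenium ion, then desilylation) releases the non-stabilised carbonyl ylide 16, which adds as the 4π component across the electron-poor C3=C4 bond of 12 in a suprafacial [3+2] cycloaddition. The closest known reaction type is the silicon-based generation of non-stabilised carbonyl ylides from α-chloroalkyl silylmethyl ethers and their cycloaddition to α,β-unsaturated esters. The THF ring closes by formation of both C–C bonds in this one cycloaddition (not by a separate Baldwin-type cyclisation), giving the cis-fused furo[3,4-c]furanone. C3a and C6a follow from suprafacial addition to the ring-locked Z-alkene on the face anti to the C5 aryl group of 12, and C6 from exo approach of the E-shaped ylide, which places its aryl group on the convex face, trans to the lactone carbonyl. The regioselectivity needed (ylide CH2 to the β-carbon, aryl-bearing carbon to the α-carbon) should follow from Michael-like attack of the more nucleophilic, smaller CH2 terminus, which leaves the aryl-stabilised oxocarbenium end to close on the α-carbon. The C5 configuration of 12 must survive, which is why the silyl ether is kept in excess over fluoride and fluoride is added last.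

Step 10
Reactants: 17 cycloadduct
Product: 18 (2S,3S,4R)-4-(4-{[(1R,2R)-1,3-dihydroxy-1-(4-hydroxy-3-methoxyphenyl)propan-2-yl]oxy}-3-methoxybenzyl)-2-(4-hydroxy-3-methoxyphenyl)tetrahydrofuran-3-carboxylic acid
Conditions: H2 (1 atm), 10% Pd/C, EtOAc–MeOH, rt, stopped when the lactone is consumed
Reagents that add atoms: none
Why: hydrogenolysis should cleave the benzylic carboxylate C–O bond of the lactone (C7' becomes CH2), both O-benzyl ethers and the benzylidene acetal, while the poorer leaving groups (THF benzylic ether, side-chain benzylic hydroxyl) are spared under neutral conditions and no stereocentre is touched.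

Step 11
Reactants: 18 acid
Product: 19 (1R,2R)-1-(4-hydroxy-3-methoxyphenyl)-2-(4-{[(3R,4R,5S)-5-(4-hydroxy-3-methoxyphenyl)-4-(hydroxymethyl)tetrahydrofuran-3-yl]methyl}-2-methoxyphenoxy)propane-1,3-diol (target)
Conditions: BH3·SMe2 (excess), THF, 0 °C to rt; MeOH
Reagents that add atoms: none
Why: borane reduction of a carboxylic acid through the acyloxyborane is chemoselective; phenols and alcohols only form borates that methanolysis releases, and C3 is not epimerised.

**Compound list**

1 | 4-bromo-2-methoxyphenol | COc1cc(Br)ccc1O | starting material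
2 | (S)-4-benzyl-3-(chloroacetyl)oxazolidin-2-one | O=C1OC[C@H](Cc2ccccc2)N1C(=O)CCl | starting material
3 | (S)-4-benzyl-3-[(4-bromo-2-methoxyphenoxy)acetyl]oxazolidin-2-one | COc1cc(Br)ccc1OCC(=O)N1[C@@H](Cc2ccccc2)COC1=O | intermediate
4 | 4-(benzyloxy)-3-methoxybenzaldehyde | COc1cc(C=O)ccc1OCc1ccccc1 | starting material
5 | (S)-4-benzyl-3-[(2S,3R)-3-BnV-2-(4-bromo-2-methoxyphenoxy)-3-hydroxypropanoyl]oxazolidin-2-one | COc1cc([C@@H](O)[C@@H](C(=O)N2[C@@H](Cc3ccccc3)COC2=O)Oc2ccc(Br)cc2OC)ccc1OCc1ccccc1 | intermediate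
6 | (1R,2R)-1-BnV-2-(4-bromo-2-methoxyphenoxy)propane-1,3-diol | COc1cc([C@@H](O)[C@@H](CO)Oc2ccc(Br)cc2OC)ccc1OCc1ccccc1 | intermediate
7 | (2S,4R,5R)-4-BnV-5-(4-bromo-2-methoxyphenoxy)-2-phenyl-1,3-dioxane | COc1cc([C@H]2O[C@@H](c3ccccc3)OC[C@H]2Oc4ccc(Br)cc4OC)ccc1OCc1ccccc1 | intermediate
8 | 4-{[(2S,4R,5R)-4-BnV-2-phenyl-1,3-dioxan-5-yl]oxy}-3-methoxybenzaldehyde (Q-CHO) | COc1cc([C@H]2O[C@@H](c3ccccc3)OC[C@H]2Oc4ccc(C=O)cc4OC)ccc1OCc1ccccc1 | intermediate
9 | methyl propiolate | C#CC(=O)OC | starting material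
10 | methyl (R)-4-hydroxy-4-Q-but-2-ynoate | COc1cc([C@H]2O[C@@H](c3ccccc3)OC[C@H]2Oc4ccc([C@@H](O)C#CC(=O)OC)cc4OC)ccc1OCc1ccccc1 | intermediate
11 | methyl (2Z,4S)-4-hydroxy-4-Q-but-2-enoate | COc1cc([C@H]2O[C@@H](c3ccccc3)OC[C@H]2Oc4ccc([C@@H](O)/C=C\C(=O)OC)cc4OC)ccc1OCc1ccccc1 | intermediate (not isolated)
12 | (S)-5-Q-furan-2(5H)-one | COc1cc([C@H]2O[C@@H](c3ccccc3)OC[C@H]2Oc4ccc([C@@H]5C=CC(=O)O5)cc4OC)ccc1OCc1ccccc1 | intermediate
13 | (trimethylsilyl)methanol | C[Si](C)(C)CO | starting material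
14 | 4-(benzyloxy)-3-methoxybenzaldehyde bis[(trimethylsilyl)methyl] acetal | COc1cc(C(OC[Si](C)(C)C)OC[Si](C)(C)C)ccc1OCc1ccccc1 | intermediate
15 | chloro(BnV)methyl (trimethylsilyl)methyl ether (either configuration) | COc1cc(C(Cl)OC[Si](C)(C)C)ccc1OCc1ccccc1 | intermediate (not isolated)
16 | carbonyl ylide BnV-CH=O(+)-CH2(−) | COc1cc(C=[O+][CH2-])ccc1OCc1ccccc1 | intermediate (not isolated)
17 | (3S,3aR,6S,6aS)-6-BnV-3-Q-tetrahydro-1H,3H-furo[3,4-c]furan-1-one | COc1cc([C@H]2O[C@@H](c3ccccc3)OC[C@H]2Oc4ccc([C@@H]5[C@H]6CO[C@H](c7ccc(OCc8ccccc8)c(OC)c7)[C@H]6C(=O)O5)cc4OC)ccc1OCc1ccccc1 | intermediate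
18 | (2S,3S,4R)-4-(4-{[(1R,2R)-1,3-dihydroxy-1-(4-hydroxy-3-methoxyphenyl)propan-2-yl]oxy}-3-methoxybenzyl)-2-(4-hydroxy-3-methoxyphenyl)tetrahydrofuran-3-carboxylic acid | COc1cc([C@@H](O)[C@@H](CO)Oc2ccc(C[C@H]3CO[C@H](c4ccc(O)c(OC)c4)[C@H]3C(=O)O)cc2OC)ccc1O | intermediate
19 | (1R,2R)-1-(4-hydroxy-3-methoxyphenyl)-2-(4-{[(3R,4R,5S)-5-(4-hydroxy-3-methoxyphenyl)-4-(hydroxymethyl)tetrahydrofuran-3-yl]methyl}-2-methoxyphenoxy)propane-1,3-diol | COc1cc([C@@H](O)[C@@H](CO)Oc2ccc(C[C@H]3CO[C@H](c4ccc(O)c(OC)c4)[C@H]3CO)cc2OC)ccc1O | target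

**Count and risks**

Total steps: 11. Longest linear sequence: 10 (steps 1–7, 9, 10, 11).

Step 9. What may go wrong: fluoride may deprotonate C5 of butenolide 12, racemising it or moving the double bond before the ylide is trapped; exo or regiocontrol in the cycloaddition may also be incomplete.
Fallback (sets out from 8, comes back at 19): the THF ring is built by the classical lactone aldol and cycloetherification sequence instead. Stobbe condensation of 8 with dimethyl succinate (NaOMe, MeOH, reflux) should give (E)-3-(methoxycarbonyl)-4-Q-but-3-enoic acid F1. Rhodium–bisphosphine asymmetric hydrogenation of its triethylammonium salt should give (R)-3-(methoxycarbonyl)-4-Q-butanoic acid F2. Reduction of the ester group of the potassium carboxylate with Ca(BH4)2 (EtOH, 0 °C), then acidification, should give (R)-4-(Q-methyl)dihydrofuran-2(3H)-one F3. Its lithium enolate (LiHMDS, THF, −78 °C) should add to aldehyde 4 anti to the benzyl group to give (3S,4R)-3-[BnV(hydroxy)methyl]-4-(Q-methyl)dihydrofuran-2(3H)-one F4 as carbinol epimers. LiAlH4 should then give (2R,3R)-2-[BnV(hydroxy)methyl]-3-(Q-methyl)butane-1,4-diol F5. Catalytic CSA in CH2Cl2 at 0 °C should ionise the p-alkoxybenzylic alcohol so that the C4 hydroxyl closes the 2,3-trans ring, giving [(2S,3R,4R)-2-BnV-4-(Q-methyl)tetrahydrofuran-3-yl]methanol F6. Hydrogenolysis (H2, Pd/C, EtOAc) of the benzyl ethers and the benzylidene acetal should then give 19.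

Step 10. What may go wrong: over-hydrogenolysis (loss of the THF benzylic C–O bond or of the side-chain benzylic hydroxyl), or sluggish cleavage of the lactone C–O bond.
Fallback (sets out from 17, comes back at 18): the lactone is opened by nucleophilic alkyl–oxygen cleavage and a radical reduction, so that hydrogenolysis only has to remove benzyl-type protecting groups. Sodium phenylselenolate ((PhSe)2, NaBH4; then 18-crown-6, THF/HMPA, 60 °C) should attack the benzylic lactone carbon with inversion to give (2S,3S,4R)-2-BnV-4-[(R)-(phenylselanyl)(Q)methyl]tetrahydrofuran-3-carboxylic acid F7. Bu3SnH/AIBN (toluene, 80 °C) should replace selenium by hydrogen to give (2S,3S,4R)-2-BnV-4-(Q-methyl)tetrahydrofuran-3-carboxylic acid F8. Brief hydrogenolysis (H2, Pd/C, EtOAc) of the two benzyl ethers and the benzylidene acetal should give 18.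

Step 6. What may go wrong: low enantioselectivity in the alkynyl transfer to an electron-rich, Lewis-basic aryl aldehyde.
Fallback (sets out from 8, comes back at 10): the carbinol centre is set by asymmetric ketone reduction instead of asymmetric C–C bond formation. Lithiated methyl propiolate (LiHMDS, THF, −78 °C) should add to 8 to give methyl 4-hydroxy-4-Q-but-2-ynoate F9 as both carbinol epimers. MnO2 (CH2Cl2) should give methyl 4-oxo-4-Q-but-2-ynoate F10. Corey–Bakshi–Shibata reduction with the (R)-methyl oxazaborolidine and catecholborane (−78 °C; aryl as the large group) should give 10.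

**Further compounds**

F1 | step 9 | (E)-3-(methoxycarbonyl)-4-Q-but-3-enoic acid | COc1cc([C@H]2O[C@@H](c3ccccc3)OC[C@H]2Oc4ccc(/C=C(\CC(=O)O)C(=O)OC)cc4OC)ccc1OCc1ccccc1
F2 | step 9 | (R)-3-(methoxycarbonyl)-4-Q-butanoic acid | COc1cc([C@H]2O[C@@H](c3ccccc3)OC[C@H]2Oc4ccc(C[C@H](CC(=O)O)C(=O)OC)cc4OC)ccc1OCc1ccccc1
F3 | step 9 | (R)-4-(Q-methyl)dihydrofuran-2(3H)-one | COc1cc([C@H]2O[C@@H](c3ccccc3)OC[C@H]2Oc4ccc(C[C@@H]5CC(=O)OC5)cc4OC)ccc1OCc1ccccc1
F4 | step 9 | (3S,4R)-3-[BnV(hydroxy)methyl]-4-(Q-methyl)dihydrofuran-2(3H)-one (carbinol epimers) | COc1cc([C@H]2O[C@@H](c3ccccc3)OC[C@H]2Oc4ccc(C[C@@H]5[C@@H](C(O)c6ccc(OCc7ccccc7)c(OC)c6)C(=O)OC5)cc4OC)ccc1OCc1ccccc1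
F5 | step 9 | (2R,3R)-2-[BnV(hydroxy)methyl]-3-(Q-methyl)butane-1,4-diol (carbinol epimers) | COc1cc([C@H]2O[C@@H](c3ccccc3)OC[C@H]2Oc4ccc(C[C@@H](CO)[C@H](CO)C(O)c6ccc(OCc7ccccc7)c(OC)c6)cc4OC)ccc1OCc1ccccc1
F6 | step 9 | [(2S,3R,4R)-2-BnV-4-(Q-methyl)tetrahydrofuran-3-yl]methanol | COc1cc([C@H]2O[C@@H](c3ccccc3)OC[C@H]2Oc4ccc(C[C@H]5CO[C@H](c6ccc(OCc7ccccc7)c(OC)c6)[C@H]5CO)cc4OC)ccc1OCc1ccccc1
F7 | step 10 | (2S,3S,4R)-2-BnV-4-[(R)-(phenylselanyl)(Q)methyl]tetrahydrofuran-3-carboxylic acid | COc1cc([C@H]2O[C@@H](c3ccccc3)OC[C@H]2Oc4ccc([C@H]([Se]c5ccccc5)[C@H]6CO[C@H](c7ccc(OCc8ccccc8)c(OC)c7)[C@H]6C(=O)O)cc4OC)ccc1OCc1ccccc1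
F8 | step 10 | (2S,3S,4R)-2-BnV-4-(Q-methyl)tetrahydrofuran-3-carboxylic acid | COc1cc([C@H]2O[C@@H](c3ccccc3)OC[C@H]2Oc4ccc(C[C@H]6CO[C@H](c7ccc(OCc8ccccc8)c(OC)c7)[C@H]6C(=O)O)cc4OC)ccc1OCc1ccccc1
F9 | step 6 | methyl 4-hydroxy-4-Q-but-2-ynoate (both carbinol epimers) | COc1cc([C@H]2O[C@@H](c3ccccc3)OC[C@H]2Oc4ccc(C(O)C#CC(=O)OC)cc4OC)ccc1OCc1ccccc1
F10 | step 6 | methyl 4-oxo-4-Q-but-2-ynoate | COc1cc([C@H]2O[C@@H](c3ccccc3)OC[C@H]2Oc4ccc(C(=O)C#CC(=O)OC)cc4OC)ccc1OCc1ccccc1
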